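## Structural features

The target 20 is a chrysin-type flavone. Benzo ring A (C4a–C8a, a phloroglucinol pattern with free hydroxyls at C5 and C7) is fused to 4-pyranone ring C, which carries phenyl ring B at C2. C8 of ring A is bonded to C2' of a 1-methylpiperidine. C2' is the only stereocentre (R), so its configuration must be set absolutely, with no neighbouring centre to relay from. C2' is benzylic to a 2,4,6-trioxygenated arene and alpha to a basic tertiary nitrogen, so C2'–N1' is the bond of a phenolic Mannich base. Ionisation under acid or Lewis acid, or expulsion of nitrogen through an ortho-quinone methide once O7 is free, would open the ring reversibly and erode the configuration. Other fragile points are the 5-hydroxy-4-pyranone (8→6 isomerisation by Wessely–Moser ring opening in hot strong acid) and the basic nitrogen, which binds transition metals. The real difficulties are to create C2' in one absolute sense on a doubly ortho-substituted, very electron-rich arene and keep it, and to place the piperidine at C8 and not C6, which depends on which ring A oxygen becomes O1. The key step exploits the fact that C3' to C6' are bare methylenes: C3'–C4' can be an alkene closed by metathesis from a diene in which N1'–CH3, N1'–C6' and N1'–C2' already exist.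

## Logic of the disconnections

**20 from 18.** The two O–CH3 bonds at O5 and O7 are cut last. Methyl ethers survive every earlier operation (hydride, base, ruthenium, hydrogen, Friedel–Crafts), and a capped O7 keeps the ortho-quinone methide pathway closed for as long as possible. The forward step must cleave both ethers, including the less reactive one at O7, cold enough to leave C2'–N1' intact.

**18 from 15 and 16.** Ring C is cut at O1–C2 and C2–C3, with 17 as the link between the two pieces. This removes rings B and C in one operation and leaves a piperidinyl arene. Because 15 has a single free phenol, ring C can close in one direction only. The forward step must C-acylate the ketone enolate and dehydrate without touching C2'.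

**15 from 12.** The aryl–acetyl bond C4a–C4 is cut and the free phenol is taken back to its methyl ether. The two unsubstituted ring positions of 12 are equivalent, so the acyl carbon can enter only one kind of site, and 12 is much simpler than 15. The forward step must cleave, of the two methoxy groups ortho to the new ketone, the one that also flanks the piperidine; that oxygen becomes O1 and fixes the piperidine at C8.

**12 from 11.** A C3'=C4' double bond is introduced retrosynthetically. It adds no stereocentre and turns a saturated ring into one that metathesis can make. The forward hydrogenation must not move the alkene towards C2' or hydrogenolyse the benzylic, allylic C2'–N1' bond.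

**11 from 8 (key step).** C3'=C4' is cut to two terminal alkenes. All bonds to nitrogen and the stereocentre are already present in 8, so the closure is one catalytic step that creates no stereocentre and loses only ethene. The basic amine must be made compatible with the ruthenium carbene, which is done by reacting the salt 9, and ring closure must outrun intermolecular metathesis and alkene migration.

**8 from 6 and 7.** The C2'–N1' bond is cut. This is the only disconnection that touches the stereocentre. It divides 8 into the achiral linear carbonate 6 and the achiral amine 7, which delivers N-methyl and the butenyl arm together. The forward step must be branched-selective and enantioselective on an allyl unit whose aryl group has two ortho substituents.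

**6 from 5, 3, 1 and 2.** The carbonate C–O bond is cut to give 5, 5 is related to 3 by reduction (through 4), and the C=C bond of 3 is cut to 1 and 2. The E-alkene and the three-carbon chain (C2', C3' and the carbon later lost as ethene) come from a stabilised phosphonate olefination of a commercial aldehyde. The forward steps need E selectivity and non-acidic handling, because the trimethoxycinnamyl system ionises easily.

## Other disconnections considered

**Alternative 1:** The cut goes through ring A (C7–C8, C4a–C8a and C6–C7), so the arene is built on a piperidine that already owns C2'.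
- Forward: the chiral-pool ester A1 (methyl (R)-1-(tert-butoxycarbonyl)piperidine-2-carboxylate) would be homologated through its ynolate to the siloxyalkyne A2 (tert-butyl (R)-2-{[tri(propan-2-yl)silyl]oxyethynyl}piperidine-1-carboxylate). A2 would be heated with the cyclobutenone A3 (3-ethoxycyclobut-2-en-1-one). Four-electron opening of A3 to a vinylketene, [2+2] cycloaddition with A2, a second four-electron opening, six-electron closure and tautomerisation would give the phenol A4 (tert-butyl (R)-2-[4-ethoxy-2-hydroxy-6-(triisopropylsilyloxy)phenyl]piperidine-1-carboxylate).
- In favour: the configuration is bought, not induced. The hindered aryl–C2' bond never has to be formed. The three oxygens emerge differentiated, so the oxygen that becomes O1 is chosen by protecting group and not by selective demethylation. On these three points this alternative is the better plan.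
- Against: the homologation runs under strongly basic conditions next to an alpha-amino ester stereocentre. A4 still lacks the C4 carbon, so ring acylation, ring C closure, conversion of the carbamate into N-methyl and removal of silyl and ethyl groups remain. The O-ethyl ether is no easier to cleave at the end than a methyl ether. The count would be about ten steps against nine, with a costly cyclobutenone.
- Comparison: the cascade is thermal and multi-event, whereas the chosen closure is a single catalytic event. On exposure of the benzylic C–N bond to Lewis acid in the endgame the two plans are equal.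

**Alternative 2:** The cut is N1'=C2' of a cyclic imine, with the C2'–H bond made afterwards by asymmetric reduction.
- Forward: the lactam A5 (tert-butyl 2-oxopiperidine-1-carboxylate) would be opened by the aryllithium from A6 (1,3,5-trimethoxybenzene) to the amino ketone A7 (tert-butyl [5-oxo-5-(2,4,6-trimethoxyphenyl)pentyl]carbamate). Acid would remove the carbamate and the amine would condense to the imine A8 (6-(2,4,6-trimethoxyphenyl)-2,3,4,5-tetrahydropyridine). RuCl(p-cymene)(TsDPEN) of the appropriate handedness with HCO2H/Et3N would reduce it in the same flask to A9 ((R)-2-(2,4,6-trimethoxyphenyl)piperidine), and N-methylation would give 12.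
- In favour: three steps to 12 against six, cheap achiral materials, a condensation that is hard to get wrong, and no alkene to hydrogenate. In step economy this alternative is clearly the better.
- Against: the hydride must distinguish the faces of a ketimine whose aryl group bears two ortho methoxy groups and is twisted out of the C=N plane. That removes the flat aryl face this catalyst class uses for recognition, and the three donor groups make the iminium ion a weak hydride acceptor. An amine of insufficient purity could only be upgraded by salt resolution.
- Comparison: the chosen plan has the same kind of doubt in step 4 (an ortho,ortho-disubstituted aryl group in an asymmetric catalytic step), so on stereochemical risk the two are about equal. The chosen plan brings N-methyl in with the nitrogen; the alternative needs a separate but trivial methylation. From 12 onward the routes coincide.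

**Alternative 3:** The cuts are C2'–C3' (with the stereocentre) and N1'–C6'.
- Forward: aldehyde 1 would be condensed with the auxiliary A10 ((S)-2-methylpropane-2-sulfinamide) to the aldimine A11 ((S,E)-2-methyl-N-[(2,4,6-trimethoxyphenyl)methylidene]propane-2-sulfinamide). The Grignard reagent A12 (4-chlorobutylmagnesium bromide) would add through a six-membered chelate in which magnesium is held by the sulfinyl oxygen. Added alkoxide base would then let the sulfinamide nitrogen displace chloride (6-exo-tet) to give A13 ((R)-1-[(S)-tert-butylsulfinyl]-2-(2,4,6-trimethoxyphenyl)piperidine). Acid removal of the auxiliary and N-methylation would give 12.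
- In favour: four steps to 12 against six and no transition metal. The stereochemical outcome is a diastereomer ratio, so the minor isomer could be removed by chromatography or crystallisation before the auxiliary is cleaved. On step economy and on the possibility of upgrading configurational purity this alternative is the better.
- Against: the ortho methoxy groups can compete with the sulfinyl oxygen for magnesium, which can lower or invert the facial selectivity. The 2,6-disubstituted aldimine is hindered. The auxiliary is stoichiometric and must be removed with acid from a very acid-sensitive benzylic amine.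
- Comparison: the chosen plan is catalytic in the chiral element and brings N-methyl with the nucleophile, but is two steps longer. The endgame and its risks are identical.

Key step: step 5

Assumption: in step 4, L is the phosphoramidite from (R)-BINOL and bis[(R)-1-(2-methoxyphenyl)ethyl]amine, taken by analogy with aryl-substituted allylic carbonates to be the antipode that gives the R amine; if the sense of induction were opposite on this substrate, the mirror-image ligand would be used.

## Route

Step 1
Reactants: 1 2,4,6-trimethoxybenzaldehyde; 2 triethyl phosphonoacetate
Product: 3 ethyl (E)-3-(2,4,6-trimethoxyphenyl)prop-2-enoate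
Conditions: NaH, THF, 0 °C → 65 °C
Reagents that add atoms: none
Why: Horner–Wadsworth–Emmons olefination; the stabilised phosphonate anion adds reversibly and eliminates through the anti oxaphosphetane to the E ester, and heating overcomes the low electrophilicity of the hindered, electron-rich aldehyde.

Step 2
Reactants: 3 ethyl (E)-3-(2,4,6-trimethoxyphenyl)prop-2-enoate
Product: 5 (E)-3-(2,4,6-trimethoxyphenyl)prop-2-en-1-ol, via (E)-3-(2,4,6-trimethoxyphenyl)prop-2-enal 4 (not isolated)
Conditions: i-Bu2AlH (2.5 equiv), CH2Cl2, −78 → 0 °C; aq. KNaC4H4O6
Reagents that add atoms: none
Why: 1,2-Reduction of the conjugated ester by the electrophilic aluminium hydride through aldehyde 4, which is reduced faster than it accumulates; the tartrate work-up avoids acid, to which the trimethoxycinnamyl alcohol is sensitive.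

Step 3
Reactants: 5 (E)-3-(2,4,6-trimethoxyphenyl)prop-2-en-1-ol
Product: 6 methyl (E)-3-(2,4,6-trimethoxyphenyl)prop-2-en-1-yl carbonate
Conditions: ClCO2Me, pyridine, CH2Cl2, 0 °C
Reagents that add atoms: methyl chloroformate, COC(=O)Cl
Why: Acylation of the primary allylic alcohol by a chloroformate with pyridine as base and nucleophilic catalyst; the methyl carbonate is the standard leaving group for iridium allyl chemistry and supplies its own base on ionisation.

Step 4
Reactants: 6 methyl (E)-3-(2,4,6-trimethoxyphenyl)prop-2-en-1-yl carbonate; 7 N-methylbut-3-en-1-amine
Product: 8 (R)-N-methyl-N-[1-(2,4,6-trimethoxyphenyl)prop-2-en-1-yl]but-3-en-1-amine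
Conditions: [Ir(cod)Cl]2 (2 mol %), L (4 mol %), n-PrNH2 (pre-activation), THF, rt
Reagents that add atoms: none
Why: Iridium-catalysed asymmetric allylic amination; the cyclometalated iridium phosphoramidite complex ionises 6 to an allyl complex of trivalent iridium and the secondary amine attacks the aryl-substituted terminus from the face opposite to the metal, which gives the branched amine. The ligand decides which enantiotopic face of the allyl unit is bound and so sets C2' as R.

Step 5
Reactants: 8 (R)-N-methyl-N-[1-(2,4,6-trimethoxyphenyl)prop-2-en-1-yl]but-3-en-1-amine
Product: 11 (R)-1-methyl-6-(2,4,6-trimethoxyphenyl)-1,2,3,6-tetrahydropyridine, via diene ammonium tosylate 9 (not isolated), via tetrahydropyridinium tosylate 10 (not isolated)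
Conditions: TsOH·H2O (1.05 equiv), CH2Cl2, rt; second-generation Grubbs catalyst (H2IMes)(PCy3)Cl2Ru=CHPh (5 mol %), CH2Cl2 (0.02 M), 40 °C; then aq. NaOH
Reagents that add atoms: none
Why: Ring-closing olefin metathesis of an amine salt; the closest known reaction type is ring closure of protonated diene amines to 1,2,3,6-tetrahydropyridines. After loss of PCy3 the ruthenium benzylidene undergoes [2+2] cycloaddition with the unhindered butenyl terminus of 9 and cycloreversion, which loads the metal on C4'. The new alkylidene adds across the vinyl group on C2' to a ruthenacyclobutane, whose cycloreversion forms C3'=C4' and a ruthenium methylidene that carries the cycle on and ends as ethene. The six-membered ring is thus closed by intramolecular alkene metathesis, the ring alkene can only be cis, and escape of ethene makes the closure irreversible. No stereocentre is created; C2' was set in step 4 and none of its bonds is made or broken. The step needs ring closure to win over dimerisation, which the unstrained six-membered ring and dilution secure, and metathesis to win over amine binding and alkene migration, which full protonation of nitrogen secures. A mild temperature and prompt basification limit ionisation of the benzylic, allylic ammonium ion, the one pathway that could erode the configuration.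

Step 6
Reactants: 11 (R)-1-methyl-6-(2,4,6-trimethoxyphenyl)-1,2,3,6-tetrahydropyridine
Product: 12 (R)-1-methyl-2-(2,4,6-trimethoxyphenyl)piperidine
Conditions: H2 (1 atm), PtO2 (5 mol %), EtOAc, rt
Reagents that add atoms: none
Why: Heterogeneous hydrogenation of the cis ring alkene, which creates no stereocentre; platinum is preferred to palladium because it is less prone to move the double bond into conjugation at C2' or to hydrogenolyse the benzylic, allylic C–N bond, the two events that could harm the stereocentre.

Step 7
Reactants: 12 (R)-1-methyl-2-(2,4,6-trimethoxyphenyl)piperidine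
Product: 15 (R)-1-[2-hydroxy-4,6-dimethoxy-3-(1-methylpiperidin-2-yl)phenyl]ethan-1-one, via trimethoxy ketone 13 (not isolated), via difluoroboron chelate 14 (not isolated)
Conditions: BF3·OEt2, Ac2O, CH2Cl2, 0 °C → rt; then aq. NaOH, MeOH, rt
Reagents that add atoms: acetic anhydride, CC(=O)OC(C)=O
Why: Friedel–Crafts acetylation at one of the two equivalent free positions of the very electron-rich ring gives 13; BF3 then cleaves the methoxy group flanked by the ketone and the piperidine (twisted out of conjugation and captured in the six-membered O–B–O chelate 14), the methyl group being taken up by acetate. Nitrogen is blocked as its BF3 adduct and is not acylated, aqueous base releases phenol 15, and the reaction type is known on (2,4,6-trimethoxyphenyl)piperidines.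

Step 8
Reactants: 15 (R)-1-[2-hydroxy-4,6-dimethoxy-3-(1-methylpiperidin-2-yl)phenyl]ethan-1-one; 16 methyl benzoate
Product: 18 5,7-dimethoxy-8-[(2R)-1-methylpiperidin-2-yl]-2-phenyl-4H-chromen-4-one, via 1,3-diketone 17 (not isolated)
Conditions: NaH, DMF, 0 °C → rt; then conc. HCl, rt → 50 °C; aq. NaOH to pH 9
Reagents that add atoms: none
Why: Claisen-type C-benzoylation of the ketone enolate of the phenoxide gives 17, the same diketone that a Baker–Venkataraman rearrangement would give; acid then promotes addition of the only free phenol to the benzoyl carbonyl (6-exo-trig hemiketal) and dehydration to the 4-pyranone. Because O1 can come only from the phenol next to C8, the piperidine is fixed at C8, and C2' has no acidic hydrogen under these conditions.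

Step 9
Reactants: 18 5,7-dimethoxy-8-[(2R)-1-methylpiperidin-2-yl]-2-phenyl-4H-chromen-4-one
Product: 20 5,7-dihydroxy-8-[(2R)-1-methylpiperidin-2-yl]-2-phenyl-4H-chromen-4-one, via 7-O-methyl ether 19 (not isolated)
Conditions: BBr3 (6 equiv), CH2Cl2, −78 °C → rt; then H2O, NaHCO3, 0 °C
Reagents that add atoms: none
Why: Lewis-acid ether cleavage, in which boron binds the ether oxygen and bromide attacks the methyl group (SN2); the 5-methoxy group, chelated to the C4 carbonyl, should fall first (19) and the 7-methoxy group needs the excess reagent and room temperature. One equivalent of reagent is held by the amine, and a cold, near-neutral work-up limits ring opening of the phenolic Mannich base.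

## Compound list

1 | 2,4,6-trimethoxybenzaldehyde | COc1cc(OC)c(C=O)c(OC)c1 | starting material
2 | triethyl phosphonoacetate | CCOC(=O)CP(=O)(OCC)OCC | starting material
3 | ethyl (E)-3-(2,4,6-trimethoxyphenyl)prop-2-enoate | CCOC(=O)/C=C/c1c(OC)cc(OC)cc1OC | intermediate
4 | (E)-3-(2,4,6-trimethoxyphenyl)prop-2-enal | O=C/C=C/c1c(OC)cc(OC)cc1OC | intermediate
5 | (E)-3-(2,4,6-trimethoxyphenyl)prop-2-en-1-ol | OC/C=C/c1c(OC)cc(OC)cc1OC | intermediate
6 | methyl (E)-3-(2,4,6-trimethoxyphenyl)prop-2-en-1-yl carbonate | COC(=O)OC/C=C/c1c(OC)cc(OC)cc1OC | intermediate
7 | N-methylbut-3-en-1-amine | C=CCCNC | starting material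
8 | (R)-N-methyl-N-[1-(2,4,6-trimethoxyphenyl)prop-2-en-1-yl]but-3-en-1-amine | C=CCCN(C)[C@H](C=C)c1c(OC)cc(OC)cc1OC | intermediate
9 | (R)-N-methyl-N-[1-(2,4,6-trimethoxyphenyl)prop-2-en-1-yl]but-3-en-1-aminium 4-methylbenzenesulfonate | C=CCC[NH+](C)[C@H](C=C)c1c(OC)cc(OC)cc1OC.Cc1ccc(cc1)S(=O)(=O)[O-] | intermediate
10 | (R)-1-methyl-6-(2,4,6-trimethoxyphenyl)-1,2,3,6-tetrahydropyridin-1-ium 4-methylbenzenesulfonate | C[NH+]1CCC=C[C@@H]1c1c(OC)cc(OC)cc1OC.Cc1ccc(cc1)S(=O)(=O)[O-] | intermediate
11 | (R)-1-methyl-6-(2,4,6-trimethoxyphenyl)-1,2,3,6-tetrahydropyridine | CN1CCC=C[C@@H]1c1c(OC)cc(OC)cc1OC | intermediate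
12 | (R)-1-methyl-2-(2,4,6-trimethoxyphenyl)piperidine | CN1CCCC[C@@H]1c1c(OC)cc(OC)cc1OC | intermediate
13 | (R)-1-[2,4,6-trimethoxy-3-(1-methylpiperidin-2-yl)phenyl]ethan-1-one | CC(=O)c1c(OC)cc(OC)c([C@H]2CCCCN2C)c1OC | intermediate
14 | difluoroboron chelate of 15: 2,2-difluoro-5,7-dimethoxy-4-methyl-8-[(2R)-1-methylpiperidin-2-yl]-1,3,2-benzodioxaborinine (O–BF2–O=C ring) | CC1=[O+][B-](F)(F)Oc2c([C@H]3CCCCN3C)c(OC)cc(OC)c21 | intermediate
15 | (R)-1-[2-hydroxy-4,6-dimethoxy-3-(1-methylpiperidin-2-yl)phenyl]ethan-1-one | CC(=O)c1c(OC)cc(OC)c([C@H]2CCCCN2C)c1O | intermediate
16 | methyl benzoate | COC(=O)c1ccccc1 | starting material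
17 | (R)-1-[2-hydroxy-4,6-dimethoxy-3-(1-methylpiperidin-2-yl)phenyl]-3-phenylpropane-1,3-dione | O=C(CC(=O)c1ccccc1)c1c(OC)cc(OC)c([C@H]2CCCCN2C)c1O | intermediate
18 | 5,7-dimethoxy-8-[(2R)-1-methylpiperidin-2-yl]-2-phenyl-4H-chromen-4-one | CN1CCCC[C@@H]1c1c(OC)cc(OC)c2c(=O)cc(-c3ccccc3)oc12 | intermediate
19 | 5-hydroxy-7-methoxy-8-[(2R)-1-methylpiperidin-2-yl]-2-phenyl-4H-chromen-4-one | CN1CCCC[C@@H]1c1c(OC)cc(O)c2c(=O)cc(-c3ccccc3)oc12 | intermediate
20 | 5,7-dihydroxy-8-[(2R)-1-methylpiperidin-2-yl]-2-phenyl-4H-chromen-4-one | CN1CCCC[C@@H]1c1c(O)cc(O)c2c(=O)cc(-c3ccccc3)oc12 | target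

## Step count and least certain steps

Total step count: 9. Longest linear sequence: 9 steps (1 to 20).

**Step 5 (key step).**
- Risk: stalled turnover through binding of traces of free amine to ruthenium, alkene migration by ruthenium hydrides formed on catalyst decay, and partial loss of configuration by reversible ionisation of the benzylic, allylic ammonium ion. The arene is extremely electron-rich and the acid that protects the catalyst also activates the C–N bond.
- Fallback (from 6, back at 11): nitrogen is carried through the metathesis as a neutral carbamate that also holds the future N-methyl carbon. Compound 6 would be aminated under the conditions of step 4 with but-3-en-1-amine to give (R)-N-[1-(2,4,6-trimethoxyphenyl)prop-2-en-1-yl]but-3-en-1-amine F1. ClCO2Me and Et3N would convert it into methyl (R)-but-3-en-1-yl[1-(2,4,6-trimethoxyphenyl)prop-2-en-1-yl]carbamate F2. Ring-closing metathesis with the same ruthenium catalyst and no acid would give methyl (R)-6-(2,4,6-trimethoxyphenyl)-3,6-dihydropyridine-1(2H)-carboxylate F3, and LiAlH4 in THF would reduce the carbamate to N-methyl, which is 11.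

**Step 4.**
- Risk: low enantioselectivity or low branched selectivity, because the two ortho methoxy groups twist the aryl ring out of the allyl plane and hinder attack at the benzylic terminus. The electron-rich branched amine may also re-ionise on the catalyst and drift to the linear isomer on long reaction times.
- Fallback (from 1, back at 8): auxiliary control with separable diastereomers. Aldehyde 1 would be condensed with (S)-2-methylpropane-2-sulfinamide and Ti(OEt)4 to (S,E)-2-methyl-N-[(2,4,6-trimethoxyphenyl)methylidene]propane-2-sulfinamide F4. CH2=CHMgBr in CH2Cl2 at −78 °C should add through the six-membered magnesium chelate to give (S)-2-methyl-N-[(R)-1-(2,4,6-trimethoxyphenyl)prop-2-en-1-yl]propane-2-sulfinamide F5, which can be freed of its diastereomer. LiN(SiMe3)2 and MeI would give (S)-N,2-dimethyl-N-[(R)-1-(2,4,6-trimethoxyphenyl)prop-2-en-1-yl]propane-2-sulfinamide F6. HCl in dioxane at 0 °C would remove the auxiliary to give (R)-N-methyl-1-(2,4,6-trimethoxyphenyl)prop-2-en-1-amine F7, and alkylation with 4-bromobut-1-ene (K2CO3, MeCN) would give 8.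

**Step 7.**
- Risk: ring opening or epimerisation at C2' by ionisation of the Lewis-acid-bound benzylic amine in the strongly acidic acylating medium, and cleavage of the wrong ortho methoxy group, which would later place the piperidine at C6.
- Fallback (from 12, back at 15): the ketone is introduced by metalation instead of electrophilic substitution. n-BuLi in THF at 0 °C should lithiate 12 at a ring position flanked by two methoxy groups, and N-methoxy-N-methylacetamide would give 13, now isolated. BCl3 in CH2Cl2 at −78 → 0 °C would then cleave the methoxy group ortho to the ketone to give 15. No compound outside the compound list is made (F0).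

**Step 9.**
- Risk: incomplete cleavage of the 7-methoxy group, which lacks carbonyl chelation. If forced, erosion of configuration by ring opening through an ortho-quinone methide once O7 is free, or 8→6 isomerisation of the 5-hydroxyflavone in acid.
- Fallback (from 18, back at 20): the deprotection is divided into two operations of different mechanism. BCl3 in CH2Cl2 at −20 °C would remove only the chelated 5-O-methyl group to give 19, now isolated. NaSEt in DMF at 100 °C would then remove the 7-O-methyl group by SN2 attack of thiolate at carbon, under basic conditions in which nitrogen is never protonated, to give 20. No compound outside the compound list is made (F0).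

## Further compounds

F1 | step 5 | (R)-N-[1-(2,4,6-trimethoxyphenyl)prop-2-en-1-yl]but-3-en-1-amine | C=CCCN[C@H](C=C)c1c(OC)cc(OC)cc1OC
F2 | step 5 | methyl (R)-but-3-en-1-yl[1-(2,4,6-trimethoxyphenyl)prop-2-en-1-yl]carbamate | C=CCCN(C(=O)OC)[C@H](C=C)c1c(OC)cc(OC)cc1OC
F3 | step 5 | methyl (R)-6-(2,4,6-trimethoxyphenyl)-3,6-dihydropyridine-1(2H)-carboxylate | COC(=O)N1CCC=C[C@@H]1c1c(OC)cc(OC)cc1OC
F4 | step 4 | (S,E)-2-methyl-N-[(2,4,6-trimethoxyphenyl)methylidene]propane-2-sulfinamide | CC(C)(C)[S@](=O)/N=C/c1c(OC)cc(OC)cc1OC
F5 | step 4 | (S)-2-methyl-N-[(R)-1-(2,4,6-trimethoxyphenyl)prop-2-en-1-yl]propane-2-sulfinamide | CC(C)(C)[S@](=O)N[C@H](C=C)c1c(OC)cc(OC)cc1OC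
F6 | step 4 | (S)-N,2-dimethyl-N-[(R)-1-(2,4,6-trimethoxyphenyl)prop-2-en-1-yl]propane-2-sulfinamide | CC(C)(C)[S@](=O)N(C)[C@H](C=C)c1c(OC)cc(OC)cc1OC
F7 | step 4 | (R)-N-methyl-1-(2,4,6-trimethoxyphenyl)prop-2-en-1-amine | CN[C@H](C=C)c1c(OC)cc(OC)cc1OC
F0 | step 7 | none | none
F0 | step 9 | none | none
A1 | alternative 1 | methyl (R)-1-(tert-butoxycarbonyl)piperidine-2-carboxylate | COC(=O)[C@H]1CCCCN1C(=O)OC(C)(C)C
A2 | alternative 1 | tert-butyl (R)-2-{[tri(propan-2-yl)silyl]oxyethynyl}piperidine-1-carboxylate | CC(C)(C)OC(=O)N1CCCC[C@@H]1C#CO[Si](C(C)C)(C(C)C)C(C)C
A3 | alternative 1 | 3-ethoxycyclobut-2-en-1-one | CCOC1=CC(=O)C1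
A4 | alternative 1 | tert-butyl (R)-2-[4-ethoxy-2-hydroxy-6-(triisopropylsilyloxy)phenyl]piperidine-1-carboxylate | CC(C)(C)OC(=O)N1CCCC[C@@H]1c1c(O)cc(OCC)cc1O[Si](C(C)C)(C(C)C)C(C)C
A5 | alternative 2 | tert-butyl 2-oxopiperidine-1-carboxylate | CC(C)(C)OC(=O)N1CCCCC1=O
A6 | alternative 2 | 1,3,5-trimethoxybenzene | COc1cc(OC)cc(OC)c1
A7 | alternative 2 | tert-butyl [5-oxo-5-(2,4,6-trimethoxyphenyl)pentyl]carbamate | CC(C)(C)OC(=O)NCCCCC(=O)c1c(OC)cc(OC)cc1OC
A8 | alternative 2 | 6-(2,4,6-trimethoxyphenyl)-2,3,4,5-tetrahydropyridine | COc1cc(OC)c(C2=NCCCC2)c(OC)c1
A9 | alternative 2 | (R)-2-(2,4,6-trimethoxyphenyl)piperidine | N1CCCC[C@@H]1c1c(OC)cc(OC)cc1OC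
A10 | alternative 3 | (S)-2-methylpropane-2-sulfinamide | CC(C)(C)[S@](=O)N
A11 | alternative 3 | (S,E)-2-methyl-N-[(2,4,6-trimethoxyphenyl)methylidene]propane-2-sulfinamide | CC(C)(C)[S@](=O)/N=C/c1c(OC)cc(OC)cc1OC
A12 | alternative 3 | 4-chlorobutylmagnesium bromide | ClCCCC[Mg]Br
A13 | alternative 3 | (R)-1-[(S)-tert-butylsulfinyl]-2-(2,4,6-trimethoxyphenyl)piperidine | CC(C)(C)[S@](=O)N1CCCC[C@@H]1c1c(OC)cc(OC)cc1OC
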